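The phenyl ring of the ketone on bridgehead C1 is the only arene of the target, it is unsubstituted, and C1 is walled in by the C8 gem-dimethyl group and the C2 and C9 carbonyls. The route therefore disconnects that benzene ring itself. A slim propynoyl group is placed on C1 of the finished tetracyclic trione, and the terminal ynone 30 is then heated with 2H-pyran-2-one: [4+2] addition followed by loss of CO2 forms two C–C bonds and the aromatic ring in one operation, with no regiochemical or stereochemical issue. Precursor 30 already holds all five stereocentres, the three ring ketones and the C5 geranyl chain.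

Key step: step 20

Remarks on the chemistry
- Numbering used throughout: C1 acyl bridgehead, C2/C4 ketones flanking quaternary C3, C5 geranyl bridgehead, C6 CH2, C7 CH, C8 CMe2, C9 bridging ketone, C10 CH2, C11 CH, C12 CMe2, C13/C14 CH2. Ring A is C1/C9/C5/C6/C7/C8 and ring B is C1–C5/C9.
- Reading of the stereodescriptors: C12 lies on the C2 side of the cage. On the cyclopentane, C2 is therefore cis and C4 trans to C10. Steps 11–16 rest on this relation. The descriptors of 30 and 33 describe the same cage.
- 2H-Pyran-2-one is itself an electron-poor, partly aromatic diene, so its pairing with an ynone is not polarity-matched. The reaction is driven by heat, excess diene and irreversible CO2 loss.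
- The silyl cap is removed with buffered fluoride. Alkoxide or hydroxide would add to the ynone or cleave the non-enolisable tricarbonyl array.
- Assumption: the seven starting materials are purchasable, and the C10 centre of 13–15 forms as an epimer mixture that step 10 erases.

Step 1
Reactants: 1 methyl 3,3-dimethylpent-4-enoate
Product: 2 3,3-dimethylpent-4-en-1-ol
Conditions: LiAlH4, Et2O, 0 °C to rt
Reagents that add atoms: none
Why: Hydride reduction of the ester to the primary alcohol leaves the isolated vinyl group untouched and brings C14 to the oxidation level needed for alkylation.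

Step 2
Reactants: 2 3,3-dimethylpent-4-en-1-ol
Product: 3 5-iodo-3,3-dimethylpent-1-ene
Conditions: I2, PPh3, imidazole, CH2Cl2, 0 °C to rt
Reagents that add atoms: iodine, II
Why: Appel-type iodination of an unhindered primary alcohol proceeds by SN2 displacement of the oxyphosphonium group.

Step 3
Reactants: 3 5-iodo-3,3-dimethylpent-1-ene; 4 dimethyl malonate
Product: 5 dimethyl 2-(3,3-dimethylpent-4-en-1-yl)malonate
Conditions: NaH, 4 (2 equiv), THF/DMF, 0 to 60 °C
Reagents that add atoms: none
Why: Malonic ester alkylation with a primary iodide forms the C3–C14 bond, and excess malonate suppresses double alkylation.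

Step 4
Reactants: 5 dimethyl 2-(3,3-dimethylpent-4-en-1-yl)malonate; 6 (E)-but-2-enal
Product: 7 dimethyl 2-[(E)-3,3-dimethyl-6-oxohex-4-en-1-yl]malonate
Conditions: second-generation Hoveyda–Grubbs catalyst RuCl2(SIMes)(=CH-C6H4-2-OiPr) (5 mol %), 6 (5 equiv), CH2Cl2, 40 °C
Reagents that add atoms: none
Why: Olefin cross metathesis between a vinyl group that does not homodimerise (next to a quaternary carbon) and an enal should give the E enal with loss of propene.

Step 5
Reactants: 7 dimethyl 2-[(E)-3,3-dimethyl-6-oxohex-4-en-1-yl]malonate
Product: 8 dimethyl (2R)-3,3-dimethyl-2-(2-oxoethyl)cyclopentane-1,1-dicarboxylate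
Conditions: (R)-2-[diphenyl(trimethylsilyloxy)methyl]pyrrolidine (20 mol %), PhCO2H (20 mol %), EtOH, rt
Reagents that add atoms: none
Why: Iminium-catalysed intramolecular Michael addition (5-exo-trig, helped by the gem-dimethyl effect) closes the cyclopentane through C3–C11, and the bulky group of the R catalyst shields one face of the E, s-trans iminium ion so that C11 should form with R configuration.

Step 6
Reactants: 8 dimethyl (2R)-3,3-dimethyl-2-(2-oxoethyl)cyclopentane-1,1-dicarboxylate
Product: 9 [(1R)-2,2-bis(methoxycarbonyl)-5,5-dimethylcyclopentyl]acetic acid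
Conditions: NaClO2, NaH2PO4, 2-methylbut-2-ene, t-BuOH/H2O, rt
Reagents that add atoms: sodium chlorite, [Na+].[O-]Cl=O
Why: Pinnick oxidation converts the aldehyde into the acid under buffered conditions that leave the malonate esters and C11 (not alpha to the carbonyl) untouched.

Step 7
Reactants: 10 4,4-dimethylcyclohex-2-en-1-one
Product: 11 (1R)-4,4-dimethylcyclohex-2-en-1-ol
Conditions: (S)-2-methyl-CBS-oxazaborolidine (10 mol %), BH3·SMe2, THF, −40 °C
Reagents that add atoms: none
Why: Corey–Bakshi–Shibata reduction delivers hydride 1,2 to the enone with the alkenyl arm acting as the large group, so the S catalyst should give the R allylic alcohol that later encodes C7.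

Step 8
Reactants: 9 [(1R)-2,2-bis(methoxycarbonyl)-5,5-dimethylcyclopentyl]acetic acid; 11 (1R)-4,4-dimethylcyclohex-2-en-1-ol
Product: 12 (1R)-4,4-dimethylcyclohex-2-en-1-yl [(1R)-2,2-bis(methoxycarbonyl)-5,5-dimethylcyclopentyl]acetate
Conditions: DCC, DMAP (cat.), CH2Cl2, 0 °C to rt
Reagents that add atoms: none
Why: Steglich esterification joins the two enantioenriched halves without touching either stereocentre, and any minor enantiomer ends up in a separable diastereomer.

Step 9
Reactants: 12 (1R)-4,4-dimethylcyclohex-2-en-1-yl [(1R)-2,2-bis(methoxycarbonyl)-5,5-dimethylcyclopentyl]acetate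
Product: 15 2-[(1R)-2,2-bis(methoxycarbonyl)-5,5-dimethylcyclopentyl]-2-(6,6-dimethylcyclohex-2-en-1-yl)acetic acid (C7 as in 16), via silyl ketene acetal 13 (not isolated), via trimethylsilyl ester 14 (not isolated)
Conditions: LiN(iPr)2, THF, −78 °C; Me3SiCl; warm to rt, then 65 °C; 1 M HCl work-up
Reagents that add atoms: chlorotrimethylsilane, C[Si](C)(C)Cl (silyl group carried only by 13 and 14, absent from 15)
Why: Ireland–Claisen rearrangement forms the congested C7–C10 bond intramolecularly and, being suprafacial on the cyclohexenyl unit, transfers the C5–O configuration of 11 to C7 while moving the alkene to C5=C6, the new C10 centre being inconsequential.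

Step 10
Reactants: 15 Claisen acid
Product: 16 dimethyl (2R)-2-{[(1R)-6,6-dimethylcyclohex-2-en-1-yl]methyl}-3,3-dimethylcyclopentane-1,1-dicarboxylate
Conditions: 9-mesityl-10-phenylacridinium tetrafluoroborate (5 mol %), (PhS)2 (10 mol %), iPr2NEt (20 mol %), CF3CH2OH, 450 nm LED, rt
Reagents that add atoms: none
Why: Photoredox hydrodecarboxylation (carboxylate oxidation, loss of CO2, hydrogen-atom transfer from thiophenol to the secondary C10 radical) removes the carbon that served as the Claisen handle and leaves C7 and C11 untouched.

Step 11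
Reactants: 16 diester
Product: 17 (1S,2R)-2-{[(1R)-6,6-dimethylcyclohex-2-en-1-yl]methyl}-1-(methoxycarbonyl)-3,3-dimethylcyclopentane-1-carboxylic acid
Conditions: KOH (1.1 equiv), MeOH/H2O, rt to 40 °C; HCl work-up
Reagents that add atoms: potassium hydroxide, [K+].[OH-]
Why: Saponification of a geminal diester stops after one ester because the carboxylate deactivates its neighbour, and hydroxide should attack the ester trans to the bulky C11 side chain, which fixes C3 (free acid is the future C4, the remaining cis ester the future C2).

Step 12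
Reactants: 17 half acid
Product: 19 phenyl ester of 17 (C4 as CO2Ph and C2 as CO2Me), via acid chloride 18 (not isolated)
Conditions: (COCl)2, DMF (cat.), CH2Cl2, 0 °C to rt; then PhOH, Et3N, DMAP (cat.), CH2Cl2
Reagents that add atoms: phenol, Oc1ccccc1; oxalyl chloride, O=C(Cl)C(=O)Cl (chlorine carried only by 18)
Why: Acid chloride formation and phenolysis turn the hindered acid into an aryl ester that is clearly more electrophilic than the methyl ester yet survives the next oxidation.

Step 13
Reactants: 19 phenyl methyl diester
Product: 20 C9 enone (4-substituted 5,5-dimethylcyclohex-2-en-1-one bearing the cyclopentane diester)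
Conditions: Rh2(cap)4 (cap = caprolactamate, 1 mol %), t-BuOOH (70 % in water, 5 equiv), ClCH2CH2Cl, 40 °C
Reagents that add atoms: tert-butyl hydroperoxide, CC(C)(C)OO
Why: Catalytic allylic C–H oxidation with tert-butylperoxyl radicals abstracts hydrogen from the only allylic methylene (C9) and oxygenates the allyl radical at that less hindered terminus, remote from the crowded C7, to give the C9 enone.

Step 14
Reactants: 20 C9 enone
Product: 22 tricyclic beta-diketo ester (C4–C5 bond closed with H on C5 and C2 still CO2Me), via lithium enolate 21 (not isolated)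
Conditions: LiBH(s-Bu)3 (1.05 equiv), THF, −78 °C, then warm to rt; NH4Cl work-up
Reagents that add atoms: lithium tri-sec-butylborohydride, [Li+].CCC(C)[BH-](C(C)CC)C(C)CC (lithium carried only by 21)
Why: Conjugate hydride addition to the beta-unsubstituted cyclohexenone generates the C9/C5 enolate regiospecifically, and on warming it attacks the aryl ester in a Dieckmann-type acylation (seven-membered ring) in which C5 can bond only on the face of ring A that carries the C7 side chain.

Step 15
Reactants: 22 tricyclic beta-diketo ester; 23 geranyl bromide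
Product: 24 C5-geranyl tricyclic diketo ester
Conditions: NaH, THF/DMF, 0 °C; 23, 0 °C to rt
Reagents that add atoms: none
Why: C-Alkylation of the beta-diketone enolate with an allylic bromide makes C5 quaternary, and because C5 is a bridgehead of the bicyclo[4.3.1]decane unit the geranyl group can enter only from outside, which is the target configuration.

Step 16
Reactants: 24 C5-geranyl tricyclic diketo ester
Product: 25 des-acyl cage (tetracyclic 2,4,9-trione with H on C1)
Conditions: LiN(SiMe3)2 (1.2 equiv), THF, −78 to 0 °C; AcOH quench at −78 °C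
Reagents that add atoms: none
Why: With C5 quaternary the C9 ketone can enolise only towards C1, and the irreversibly formed lithium enolate closes ring B on the cis-disposed methyl ester (Dieckmann condensation, C1–C2 bond) with C1 fixed by the cage, while the cold acidic quench keeps methoxide from reopening the non-enolisable trione.

Step 17
Reactants: 26 3-(trimethylsilyl)propiolic acid
Product: 27 3-(trimethylsilyl)propynoyl chloride
Conditions: (COCl)2, DMF (cat.), CH2Cl2, 0 °C to rt
Reagents that add atoms: oxalyl chloride, O=C(Cl)C(=O)Cl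
Why: Chlorination of the acid under dimethylformamide catalysis gives the silyl-capped alkynoyl chloride, the cap blocking conjugate addition in the next step.

Step 18
Reactants: 25 des-acyl cage; 27 3-(trimethylsilyl)propynoyl chloride
Product: 29 C1 3-(trimethylsilyl)propynoyl cage, via bridgehead organolithium 28 (not isolated)
Conditions: lithium 2,2,6,6-tetramethylpiperidide (from n-BuLi and the amine, 1.3 equiv), THF, −78 °C; then 27 (2 equiv), −78 to −40 °C
Reagents that add atoms: lithium 2,2,6,6-tetramethylpiperidide, [Li]N1C(C)(C)CCCC1(C)C (lithium carried only by 28)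
Why: Bridgehead lithiation of bicyclo[3.3.1]nonane-2,4,9-trione cores with a hindered, non-reducing lithium amide followed by C-acylation is established for this compound class, C1–H is the only acidic hydrogen of 25, the carbanion cannot invert, and the linear acyl chloride needs little space beside the C8 methyl groups.

Step 19
Reactants: 29 C1 3-(trimethylsilyl)propynoyl cage
Product: 30 C1 propynoyl cage (terminal ynone)
Conditions: Bu4NF/AcOH (1:1, 1.1 equiv), THF, −20 °C
Reagents that add atoms: none
Why: Fluoride-induced protodesilylation of the carbonyl-activated alkynylsilane is fast at low temperature, and the acetic acid buffer excludes the basic nucleophiles that would add to the ynone or cleave the tricarbonyl array by retro-Claisen attack.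

Step 20
Reactants: 30 C1 propynoyl cage; 31 2H-pyran-2-one
Product: 33 target, via bicyclic lactone 32 (not isolated)
Conditions: 31 (5 equiv), BHT (cat.), toluene, 140 °C, sealed tube
Reagents that add atoms: none
Why: The s-cis diene locked in 2H-pyran-2-one (C3 to C6) adds suprafacially across the terminal alkyne of 30 in a concerted intermolecular [4+2] cycloaddition to give the 2-oxabicyclo[2.2.2]octa-5,7-dien-3-one 32, which at the reaction temperature expels CO2 by retro-[4+2] and so aromatises irreversibly. This is the classical pyrone–alkyne benzannulation (Diels–Alder reaction followed by cycloreversion), long used with propiolates and ethynyl ketones. The one new ring, the benzene ring, is closed by two simultaneous intermolecular C–C bond formations (pyrone C3 and C6 to the two alkyne carbons); the two bridgehead centres of 32 are transient and no stereocentre of the cage is touched. Either orientation of the pyrone leads to the same monosubstituted phenyl ketone, so regiochemistry is irrelevant. The required chemoselectivity comes from the substrate: the unhindered, carbonyl-activated, linear C≡CH unit projects away from the C8 methyl groups, whereas the two geranyl alkenes are trisubstituted, unactivated and could not aromatise. The cage has no enolisable hydrogen and no nucleophile is present, so the tricarbonyl array should survive the thermolysis.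

Compound list
1 | methyl 3,3-dimethylpent-4-enoate | COC(=O)CC(C)(C)C=C | starting material
2 | 3,3-dimethylpent-4-en-1-ol | OCCC(C)(C)C=C | intermediate
3 | 5-iodo-3,3-dimethylpent-1-ene | ICCC(C)(C)C=C | intermediate
4 | dimethyl malonate | COC(=O)CC(=O)OC | starting material
5 | dimethyl 2-(3,3-dimethylpent-4-en-1-yl)malonate | COC(=O)C(CCC(C)(C)C=C)C(=O)OC | intermediate
6 | (E)-but-2-enal | C/C=C/C=O | starting material
7 | dimethyl 2-[(E)-3,3-dimethyl-6-oxohex-4-en-1-yl]malonate | COC(=O)C(CCC(C)(C)/C=C/C=O)C(=O)OC | intermediate
8 | dimethyl (2R)-3,3-dimethyl-2-(2-oxoethyl)cyclopentane-1,1-dicarboxylate | O=CC[C@@H]1C(C)(C)CCC1(C(=O)OC)C(=O)OC | intermediate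
9 | [(1R)-2,2-bis(methoxycarbonyl)-5,5-dimethylcyclopentyl]acetic acid | OC(=O)C[C@@H]1C(C)(C)CCC1(C(=O)OC)C(=O)OC | intermediate
10 | 4,4-dimethylcyclohex-2-en-1-one | CC1(C)CCC(=O)C=C1 | starting material
11 | (1R)-4,4-dimethylcyclohex-2-en-1-ol | O[C@H]1C=CC(C)(C)CC1 | intermediate
12 | (1R)-4,4-dimethylcyclohex-2-en-1-yl [(1R)-2,2-bis(methoxycarbonyl)-5,5-dimethylcyclopentyl]acetate | O=C(C[C@@H]1C(C)(C)CCC1(C(=O)OC)C(=O)OC)O[C@H]1C=CC(C)(C)CC1 | intermediate
13 | trimethylsilyl ketene acetal of 12 (not isolated) | C[Si](C)(C)OC(=C[C@@H]1C(C)(C)CCC1(C(=O)OC)C(=O)OC)O[C@H]1C=CC(C)(C)CC1 | intermediate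
14 | trimethylsilyl ester of 15 (not isolated; C10 epimers) | C[Si](C)(C)OC(=O)C([C@@H]1C=CCCC1(C)C)[C@@H]1C(C)(C)CCC1(C(=O)OC)C(=O)OC | intermediate
15 | Claisen acid, C7–C10 bond formed, CO2H on C10 (C10 epimers) | OC(=O)C([C@@H]1C=CCCC1(C)C)[C@@H]1C(C)(C)CCC1(C(=O)OC)C(=O)OC | intermediate
16 | dimethyl (2R)-2-{[(1R)-6,6-dimethylcyclohex-2-en-1-yl]methyl}-3,3-dimethylcyclopentane-1,1-dicarboxylate | C([C@@H]1C=CCCC1(C)C)[C@@H]1C(C)(C)CCC1(C(=O)OC)C(=O)OC | intermediate
17 | (1S,2R) half acid, CO2H trans and CO2Me cis to the C11 side chain | C([C@@H]1C=CCCC1(C)C)[C@@H]1C(C)(C)CC[C@]1(C(=O)O)C(=O)OC | intermediate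
18 | acid chloride of 17 (not isolated) | C([C@@H]1C=CCCC1(C)C)[C@@H]1C(C)(C)CC[C@]1(C(=O)Cl)C(=O)OC | intermediate
19 | phenyl ester of 17 | C([C@@H]1C=CCCC1(C)C)[C@@H]1C(C)(C)CC[C@]1(C(=O)Oc2ccccc2)C(=O)OC | intermediate
20 | C9 enone of 19 | C([C@@H]1C=CC(=O)CC1(C)C)[C@@H]1C(C)(C)CC[C@]1(C(=O)Oc2ccccc2)C(=O)OC | intermediate
21 | lithium C9/C5 enolate (not isolated) | C([C@@H]1CC=C(O[Li])CC1(C)C)[C@@H]1C(C)(C)CC[C@]1(C(=O)Oc2ccccc2)C(=O)OC | intermediate
22 | tricyclic beta-diketo ester, C4–C5 closed, H on C5, C3/C5/C7/C11 as in 33 | COC(=O)[C@@]12CCC(C)(C)[C@H]1C[C@@H]3C[C@H](C2=O)C(=O)CC3(C)C | intermediate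
23 | geranyl bromide | CC(C)=CCC/C(C)=C/CBr | starting material
24 | C5-geranyl tricyclic diketo ester | COC(=O)[C@@]12CCC(C)(C)[C@H]1C[C@@H]3C[C@](C/C=C(\C)CCC=C(C)C)(C2=O)C(=O)CC3(C)C | intermediate
25 | des-acyl cage, H on C1, all other centres as in 33 | CC(C)=CCC/C(C)=C/C[C@@]12C[C@H]3C[C@@H]4C(C)(C)CC[C@]4(C1=O)C(=O)[C@@H](C2=O)C3(C)C | intermediate
26 | 3-(trimethylsilyl)propiolic acid | C[Si](C)(C)C#CC(=O)O | starting material
27 | 3-(trimethylsilyl)propynoyl chloride | C[Si](C)(C)C#CC(=O)Cl | intermediate
28 | C1 bridgehead organolithium of 25 (not isolated) | CC(C)=CCC/C(C)=C/C[C@@]12C[C@H]3C[C@@H]4C(C)(C)CC[C@]4(C1=O)C(=O)[C@@]([Li])(C2=O)C3(C)C | intermediate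
29 | C1 3-(trimethylsilyl)propynoyl cage | CC(C)=CCC/C(C)=C/C[C@@]12C[C@H]3C[C@@H]4C(C)(C)CC[C@]4(C1=O)C(=O)[C@@](C(=O)C#C[Si](C)(C)C)(C2=O)C3(C)C | intermediate
30 | C1 propynoyl cage (key-step precursor) | CC(C)=CCC/C(C)=C/C[C@@]12C[C@H]3C[C@@H]4C(C)(C)CC[C@]4(C1=O)C(=O)[C@@](C(=O)C#C)(C2=O)C3(C)C | intermediate
31 | 2H-pyran-2-one | O=c1cccco1 | starting material
32 | 2-oxabicyclo[2.2.2]octa-5,7-dien-3-one adduct (not isolated; one orientation drawn, new bridgeheads undefined) | CC(C)=CCC/C(C)=C/C[C@@]12C[C@H]3C[C@@H]4C(C)(C)CC[C@]4(C1=O)C(=O)[C@@](C(=O)C5=CC6C=CC5C(=O)O6)(C2=O)C3(C)C | intermediate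
33 | CNP0168637.1 | CC(C)=CCC/C(C)=C/C[C@@]12C[C@H]3C[C@@H]4C(C)(C)CC[C@]4(C1=O)C(=O)[C@@](C(=O)c1ccccc1)(C2=O)C3(C)C | target

Total step count: 20. Longest linear sequence: 18 (steps 1–6, 8–16, 18–20).

Steps most likely to fail

Step 20. Thermal oligomerisation of the terminal ynone or of the pyrone may outrun the polarity-mismatched cycloaddition. Fallback: starting from 30, a normal-demand Diels–Alder reaction with buta-1,3-diene (released from 3-sulfolene, toluene, 110 °C, sealed tube) should give the cyclohexa-1,4-dienyl ketone F3. Dehydrogenation with 2,3-dichloro-5,6-dicyano-1,4-benzoquinone (benzene, rt), which is far faster on a 1,4-diene than on the geranyl chain, returns to the route at 33.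

Step 18. Acyl transfer to the crowded carbanion may be slow. Residual amide base could then consume the acid chloride, or the carbanion could add at the alkyne terminus. Fallback: starting from 25, the lithio species 28 is trapped with 3-(trimethylsilyl)propynal, a smaller electrophile without a leaving group, to give the bridgehead propargylic alcohol F2 (carbinol epimers). Oxidation with 1,1,1-triacetoxy-1,1-dihydro-1,2-benziodoxol-3(1H)-one (CH2Cl2, rt) returns to the route at 29.

Step 14. Hydride may attack the ketone carbon or the aryl ester instead of C6, or proton transfer may quench the enolate before the slow seven-membered ring closure. Fallback: starting from 20, the enone is hydrogenated (H2, Pd on carbon, EtOAc) to the saturated keto diester F1. Kinetic deprotonation with LiN(SiMe3)2 (THF, −78 °C) takes a proton from the C5 methylene, because the C1 methylene is neopentyl. Warming then brings about the same acylation and returns to the route at 22.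

Further compounds
F1 | step 14 | saturated keto diester (20 with C5–C6 reduced) | C([C@@H]1CCC(=O)CC1(C)C)[C@@H]1C(C)(C)CC[C@]1(C(=O)Oc2ccccc2)C(=O)OC
F2 | step 18 | bridgehead propargylic alcohol (carbinol epimers) | CC(C)=CCC/C(C)=C/C[C@@]12C[C@H]3C[C@@H]4C(C)(C)CC[C@]4(C1=O)C(=O)[C@@](C(O)C#C[Si](C)(C)C)(C2=O)C3(C)C
F3 | step 20 | cyclohexa-1,4-dienyl ketone | CC(C)=CCC/C(C)=C/C[C@@]12C[C@H]3C[C@@H]4C(C)(C)CC[C@]4(C1=O)C(=O)[C@@](C(=O)C5=CCC=CC5)(C2=O)C3(C)C
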